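The numbers in the tables come from a simulation from invented constants; the scatter is artificial.

The winter run, with 1.6 M of coupling partner, showed me how substrate fell and how crystals followed, and from it I had to reckon the crystals in a flask holding 0.800 M.

| setting | winter | flask |
|---|---|---|
| substrate | 0.20 M | 0.20 M |
| coupling partner | 1.6 M | 0.800 M |
| remark | run made earlier |  |
| time |  | 10 h |

winter run (percent of the substrate charged)

| time / h | crystals / % | single product / % | substrate / % |
|---|---|---|---|
| 0.500 | 0 | 20 | 80 |
| 1.00 | 8 | 35 | 65 |
| 1.50 | 24 | 53 | 49 |
| 2.00 | 35 | 60 | 35 |
| 2.50 | 41 | 70 | 30 |
| 3.00 | 47 | 75 | 25 |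

(readings scatter by 2 percentage points)

- for single product the crystals are counted in
- as a solid, counted per litre of solution: crystals
- the numbers in the tables scatter with a standard deviation of 2 percentage points

- amount of crystals in percent of the substrate charged, at 1.0 h, 4.0 h and 10 h

I built that flask up one process at a time. With the main step alone, substrate + coupling partner to single product, and the coupling partner frozen at its charge (pseudo-first-order), the winter reading of 25% substrate at 3.00 h gave a rate constant of about 0.462 h⁻¹. I assumed first order in coupling partner, which that run can't test, so I reckoned 0.231 h⁻¹ for the flask, and with it 20.6% of single product by 1.0 h, 60.3% by 4.0 h and 90.1% by 10 h.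

Then I added the crystals. In the winter run, single product minus crystals, the dissolved part, stayed near 27.8% of the charge from 1.50 h on, within the scatter. So I froze it as the dissolved ceiling, the solubility as read: c(single product) in solution while crystals stand, 0.0555 M. I counted as crystals what was made above it. At 1.0 h my reckoned amount for the flask stood below the ceiling, so I gave it no crystals, and my later figures became 32.6% and 62.3%. Growth got no allowance, since the dissolved part already read 27.0% at 1.00 h.

Last I let the coupling partner be used, one for one with substrate. Taking its mean as the charge less half the substrate charge, 0.700 M, I reckoned 86.8% of single product for the flask by 10 h, which left 59.0% as crystals. I left the 4.0 h figure as it stood.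

The forecast gave 0%, 32% and 60%, holding that “crystals are simply the excess over saturation”; its last figure stood above mine. The flask gave 0%, 33.0% and 59.4%, within the tolerance.

    single product → over-reaction product (k = 1.40 × 10⁻⁷ s⁻¹)
    crystals ⇌ single product, rate k2*(cs2 - [single product]) while solid is left; crystals form when [single product] > cs2 (solubility = 0.0520 M, k = 0.00300 s⁻¹)
    substrate + coupling partner → single product (k = 9.00 × 10⁻⁵ M⁻¹ s⁻¹)
    coupling partner + bis adduct → tris adduct (k = 9.90 × 10⁻⁵ M⁻¹ s⁻¹)
    coupling partner + single product → bis adduct (k = 5.00 × 10⁻⁶ M⁻¹ s⁻¹)

The weight lay on the ceiling: in the run of this flask without the low solubility of single product, crystals went from 59.4% to 0%. The 85.6% of single product at 10.0 h, crystals counted in, less the ceiling of 0.0555 M, leaves 57.8%, and the crystals stood at 59.4%. With half the substrate, the same 0.0555 M is 55.5% of the smaller charge; counting on the same share made, I got 30.1%, and that flask held 32.4%.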